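**Retrosynthetic overview**
1. The last step cuts the west benzofuran (C3–C3a and O1–C2) into iodo-diacetate 11 and terminal alkyne 21, joined by one-pot Sonogashira coupling and deacetylative 5-endo cyclisation.
2. West half 11: resorcinol, bis-MOM ether, C2 lithiation and copper-mediated geranylation, C4 lithiation and iodination, then MOM-to-acetate exchange. Geranyl bromide is built from a C6 bromide, acetylide, Me3Al and CH2O by Zr-catalysed carboalumination, which sets the E-alkene.
3. East half 21: 3-bromophenol, Ir C–H borylation/oxidation (second oxygen), para-iodination, Sonogashira/cyclisation with 2-methylbut-3-yn-2-ol, a new OH-directed asymmetric hydrogenation that sets C2 as (R), then alkyne installation at the C–Br bond.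
4. Ring order: east benzofuran, then east dihydrobenzofuran, then west benzofuran last.

Assumptions: the stereocentre in the target SMILES is (R); one-pot sequences (borylation/oxidation, coupling/cyclisation) are counted as one step; Me3Al and paraformaldehyde are treated as C1 reagents and listed under "Reagents that add atoms".

---

**Geranyl fragment**

**Step 1**
Reactants: 1 5-bromo-2-methylpent-2-ene; 2 lithium acetylide–ethylenediamine complex
Product: 3 6-methylhept-5-en-1-yne
Conditions: DMSO, 10 °C → rt
Reagents that add atoms: none
Why: SN2 alkylation of the acetylide by a primary bromide gives the terminal enyne.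

**Step 2**
Reactants: 3 6-methylhept-5-en-1-yne
Product: 4 geraniol, (2E)-3,7-dimethylocta-2,6-dien-1-ol
Conditions: Me3Al (2 equiv), Cp2ZrCl2 (0.25 equiv), (CH2Cl)2, rt; then n-BuLi, (CH2O)n, THF, 0 °C → rt
Reagents that add atoms: trimethylaluminium, C[Al](C)C; paraformaldehyde, C=O
Why: Negishi Zr-catalysed syn-carboalumination gives the (E)-alkenylalane regioselectively, and its ate complex adds to formaldehyde with retention, fixing the 2E geometry.

**Step 3**
Reactants: 4 geraniol
Product: 5 geranyl bromide, (2E)-1-bromo-3,7-dimethylocta-2,6-diene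
Conditions: PBr3, pyridine (cat.), Et2O, −10 °C (used crude)
Reagents that add atoms: phosphorus tribromide, BrP(Br)Br
Why: Bromination of a primary allylic alcohol at low temperature proceeds without allylic transposition or E/Z loss.

**West fragment**

**Step 4**
Reactants: 6 resorcinol
Product: 7 1,3-bis(methoxymethoxy)benzene
Conditions: MOMCl, i-Pr2NEt, CH2Cl2, 0 °C → rt
Reagents that add atoms: chloromethyl methyl ether, COCCl
Why: Phenol O-alkylation installs two MOM groups that protect the phenols and direct ortho-metalation.

**Step 5**
Reactants: 7 1,3-bis(methoxymethoxy)benzene; 5 geranyl bromide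
Product: 8 2-[(2E)-3,7-dimethylocta-2,6-dien-1-yl]-1,3-bis(methoxymethoxy)benzene
Conditions: n-BuLi, THF, 0 °C → rt; CuBr·SMe2, −40 °C; then 5, −78 °C → rt
Reagents that add atoms: none
Why: Directed ortho-metalation occurs at C2 between the two OMOM groups, and the aryl copper species alkylates the allylic bromide at the α-carbon (SN2) with retention of the E-alkene.

**Step 6**
Reactants: 8
Product: 9 3-[(2E)-3,7-dimethylocta-2,6-dien-1-yl]-1-iodo-2,4-bis(methoxymethoxy)benzene
Conditions: n-BuLi, TMEDA, THF, −20 → 0 °C; then I2, −78 °C
Reagents that add atoms: iodine, II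
Why: A second MOM-directed ortho-lithiation takes the only remaining ring position ortho to OMOM (C4 = C6 by symmetry), and iodine quench at −78 °C is faster than any reaction with the alkenes.

**Step 7**
Reactants: 9
Product: 10 2-[(2E)-3,7-dimethylocta-2,6-dien-1-yl]-4-iodobenzene-1,3-diol
Conditions: 2 M HCl, MeOH, rt → 40 °C
Reagents that add atoms: none
Why: Mild acidic methanolysis cleaves the MOM acetals, while the trisubstituted alkenes are not protonated at this acidity, so chroman formation is avoided.

**Step 8**
Reactants: 10
Product: 11 2-[(2E)-3,7-dimethylocta-2,6-dien-1-yl]-4-iodo-1,3-phenylene diacetate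
Conditions: Ac2O, Et3N, DMAP (cat.), CH2Cl2, 0 °C → rt
Reagents that add atoms: acetic anhydride, CC(=O)OC(C)=O
Why: Acetylation masks both phenols so the electron-rich aryl iodide couples cleanly, and the ortho acetate is released later to close the furan.

**East fragment**

**Step 9**
Reactants: 12 3-bromophenol
Product: 13 3-bromophenyl acetate
Conditions: Ac2O, pyridine, rt
Reagents that add atoms: acetic anhydride, CC(=O)OC(C)=O
Why: Phenol acetylation gives a group that survives borylation, differentiates the two oxygens and is lost during the later cyclisation.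

**Step 10**
Reactants: 13 3-bromophenyl acetate
Product: 14 3-bromo-5-hydroxyphenyl acetate
Conditions: [Ir(OMe)(cod)]2 (1 mol%), dtbpy (2 mol%), B2pin2, THF, 80 °C; then Oxone, acetone/H2O, rt
Reagents that add atoms: Oxone (potassium peroxymonosulfate), [K+].[O-]S(=O)(=O)OO (the boron from B2pin2 is removed in the oxidation)
Why: Sterically controlled Ir-catalysed C–H borylation of a 1,3-disubstituted arene occurs at C5, and oxidation of the C–B bond gives the phenol without touching the acetate or C–Br.

**Step 11**
Reactants: 14
Product: 15 3-bromo-5-hydroxy-2-iodophenyl acetate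
Conditions: NIS, TsOH·H2O (10 mol%), MeCN, 0 °C → rt
Reagents that add atoms: N-iodosuccinimide, O=C1CCC(=O)N1I
Why: Electrophilic iodination is directed para to the free OH (as for 3,5-disubstituted phenols), which places iodine between the C–Br and C–OAc carbons.

**Step 12**
Reactants: 15; 16 2-methylbut-3-yn-2-ol
Product: 17 4-bromo-2-(2-hydroxypropan-2-yl)-1-benzofuran-6-ol
Conditions: PdCl2(PPh3)2 (3 mol%), CuI (5 mol%), Et3N, THF, rt → 40 °C; then K2CO3, MeOH, 60 °C
Reagents that add atoms: none
Why: Sonogashira coupling is selective for C–I over C–Br, and methanolysis of the ortho acetate releases a phenoxide that closes the furan by 5-endo-dig attack on the alkyne.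

**Step 13**
Reactants: 17
Product: 18 (2R)-4-bromo-2-(2-hydroxypropan-2-yl)-2,3-dihydro-1-benzofuran-6-ol
Conditions: H2 (50 bar), [Ir(cod)(L*)]BArF (2 mol%; L* = chiral bicyclic pyridine–phosphinite N,P ligand), CH2Cl2, 40 °C
Reagents that add atoms: none
Why: Proposed new method: hydroxyl-directed Ir-catalysed asymmetric hydrogenation of the C2=C3 bond of a benzofuran bearing a tertiary carbinol at C2 — the furan C2=C3 bond is only weakly aromatic and behaves as a trisubstituted enol ether, the tertiary OH sits as in an allylic alcohol and can bind the cationic Ir(III) dihydride so the alkene is held in a chelate and H2 is delivered to one enantioface chosen by the N,P ligand, setting C2; the ligand antipode that gives (R) is selected on first use and the configuration confirmed by anomalous-dispersion X-ray of bromide 18; the benzene ring, C–Br bond and phenol are not reduced by this catalyst class; the closest known reactions are Ir–N,P and Ru–NHC asymmetric hydrogenation of simple 2-alkyl- and 2-arylbenzofurans and OH-directed hydrogenation of allylic alcohols, which to my knowledge have not been shown with a tertiary carbinol at C2 or a 4-halo substituent.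

**Step 14**
Reactants: 18; 19 ethynyltrimethylsilane
Product: 20 (2R)-2-(2-hydroxypropan-2-yl)-4-[(trimethylsilyl)ethynyl]-2,3-dihydro-1-benzofuran-6-ol
Conditions: Pd(PhCN)2Cl2 (3 mol%), [HP(t-Bu)3]BF4 (6 mol%), CuI (2 mol%), i-Pr2NH, dioxane, rt → 45 °C
Reagents that add atoms: none
Why: Sonogashira coupling of an electron-rich, ortho-substituted aryl bromide with a bulky electron-rich phosphine tolerates the free phenol and tertiary alcohol and does not touch the C2 stereocentre.

**Step 15**
Reactants: 20
Product: 21 (2R)-4-ethynyl-2-(2-hydroxypropan-2-yl)-2,3-dihydro-1-benzofuran-6-ol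
Conditions: K2CO3, MeOH, rt
Reagents that add atoms: none
Why: Methanolysis of the C(sp)–Si bond gives the terminal alkyne under conditions that leave the ether stereocentre untouched.

**Fragment union**

**Step 16**
Reactants: 11; 21
Product: 22 mulberrofuran X
Conditions: PdCl2(PPh3)2 (3 mol%), CuI (5 mol%), Et3N, DMF (degassed), rt; then Cs2CO3, MeOH, 60 °C
Reagents that add atoms: none
Why: Sonogashira coupling of the aryl iodide with the aryl alkyne, followed by in-pot acetate methanolysis, lets the ortho phenoxide close the west furan (5-endo-dig, Larock/Castro-type benzofuran synthesis), while the second acetate is cleaved to the free 6-OH; geranyl, tertiary alcohol and the (R) centre are inert.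

---

**Compound list**
1 | 5-bromo-2-methylpent-2-ene | CC(C)=CCCBr | starting material
2 | lithium acetylide–ethylenediamine complex | [Li]C#C.NCCN | starting material
3 | 6-methylhept-5-en-1-yne | CC(C)=CCCC#C | intermediate
4 | geraniol, (2E)-3,7-dimethylocta-2,6-dien-1-ol | CC(C)=CCC/C(C)=C/CO | intermediate
5 | geranyl bromide, (2E)-1-bromo-3,7-dimethylocta-2,6-diene | CC(C)=CCC/C(C)=C/CBr | intermediate
6 | resorcinol | Oc1cccc(O)c1 | starting material
7 | 1,3-bis(methoxymethoxy)benzene | COCOc1cccc(OCOC)c1 | intermediate
8 | 2-[(2E)-3,7-dimethylocta-2,6-dien-1-yl]-1,3-bis(methoxymethoxy)benzene | CC(C)=CCC/C(C)=C/Cc1c(OCOC)cccc1OCOC | intermediate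
9 | 3-[(2E)-3,7-dimethylocta-2,6-dien-1-yl]-1-iodo-2,4-bis(methoxymethoxy)benzene | CC(C)=CCC/C(C)=C/Cc1c(OCOC)ccc(I)c1OCOC | intermediate
10 | 2-[(2E)-3,7-dimethylocta-2,6-dien-1-yl]-4-iodobenzene-1,3-diol | CC(C)=CCC/C(C)=C/Cc1c(O)ccc(I)c1O | intermediate
11 | 2-[(2E)-3,7-dimethylocta-2,6-dien-1-yl]-4-iodo-1,3-phenylene diacetate | CC(C)=CCC/C(C)=C/Cc1c(OC(C)=O)ccc(I)c1OC(C)=O | intermediate
12 | 3-bromophenol | Oc1cccc(Br)c1 | starting material
13 | 3-bromophenyl acetate | CC(=O)Oc1cccc(Br)c1 | intermediate
14 | 3-bromo-5-hydroxyphenyl acetate | CC(=O)Oc1cc(O)cc(Br)c1 | intermediate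
15 | 3-bromo-5-hydroxy-2-iodophenyl acetate | CC(=O)Oc1cc(O)cc(Br)c1I | intermediate
16 | 2-methylbut-3-yn-2-ol | CC(C)(O)C#C | starting material
17 | 4-bromo-2-(2-hydroxypropan-2-yl)-1-benzofuran-6-ol | CC(C)(O)c1cc2c(Br)cc(O)cc2o1 | intermediate
18 | (2R)-4-bromo-2-(2-hydroxypropan-2-yl)-2,3-dihydro-1-benzofuran-6-ol | Oc1cc(Br)c2C[C@H](C(C)(C)O)Oc2c1 | intermediate
19 | ethynyltrimethylsilane | C#C[Si](C)(C)C | starting material
20 | (2R)-2-(2-hydroxypropan-2-yl)-4-[(trimethylsilyl)ethynyl]-2,3-dihydro-1-benzofuran-6-ol | Oc1cc(C#C[Si](C)(C)C)c2C[C@H](C(C)(C)O)Oc2c1 | intermediate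
21 | (2R)-4-ethynyl-2-(2-hydroxypropan-2-yl)-2,3-dihydro-1-benzofuran-6-ol | Oc1cc(C#C)c2C[C@H](C(C)(C)O)Oc2c1 | intermediate
22 | mulberrofuran X | CC(C)=CCC/C(C)=C/Cc1c(O)ccc2cc(-c3cc(O)cc4c3C[C@H](C(C)(C)O)O4)oc12 | target

---

**Total step count:** 16
**Longest linear sequence:** 8 steps (Steps 1–3, 5–8, 16; equally Steps 9–16)

**Three steps most likely to fail**
1. **Step 13 (proposed new hydrogenation):** low conversion with the bulky C2 carbinol, or ionisation of the tertiary alcohol. Fallback with known chemistry, replacing Steps 12–13: methanolyse 15 to 5-bromo-4-iodobenzene-1,3-diol, run the Pd-catalysed enantioselective Heck/Tsuji–Trost [3+2] heteroannulation with isoprene (chiral sulfinamide–phosphine ligand) to the (R)-2-isopropenyl-dihydrobenzofuran, then Mukaiyama hydration (Mn(dpm)3, PhSiH3, O2) to give 18.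
2. **Step 6 (ring lithiation with the geranyl group present):** competing deprotonation at the benzylic/allylic CH2. Fallback: reverse the coupling polarity so that no lithiation is done on a geranylated ring. Iodinate resorcinol with ICl, bis-MOM protect, couple with TIPS-acetylene, then carry out the C2 lithiation/Cu–geranylation. After desilylation, MOM removal and acetylation, couple the west aryl alkyne with aryl bromide 18 and cyclise; Steps 14–15 are then not needed.
3. **Step 11 (iodination regiochemistry):** ortho isomers may form because the para site is flanked by Br and OAc. Fallback: fix the iodide by directed metalation before the second oxygen is introduced. Treat 3-bromophenyl MOM ether with LDA at −78 °C (lithiation between OMOM and Br) and quench with I2, then Ir-borylation/oxidation at C5, Sonogashira with 16, acidic MOM removal and Cu-mediated cyclisation to 17.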